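## Structural features

The target is an achiral, linear chain of eight benzene rings (A to H) joined only by seven diaryl ether oxygens and carrying 21 free phenolic hydroxyls. It has no stereocentre, so no neighbouring stereocentres need to be related, and no ring is joined to another by a C–C bond. Ring A is a 2,4,6-trihydroxyphenyl and ring H a 3,4,5-trihydroxyphenyl end group. Rings B and D are 2,6-dihydroxy-1,4-phenylenedioxy units, and rings C, E and G are 3,4,5-trihydroxy-1,2-phenylenedioxy units with five contiguous oxygens. The phloroglucinol-, hydroxyquinol- and pyrogallol-type rings are very easily oxidised in air and base, so all hydroxyls should stay masked until the last step; the ynol ether and silyl ketene acetal used on the way are labile to water and acid. The real difficulty is the regiocontrolled formation of seven aryl–O–aryl bonds between electron-rich rings: the D–O–E ether is flanked by four ortho oxygens and the B–O–C ether by three. Ring F is the only ring with a different pattern: C1 (oxygen to ring E), C3 (OH) and C5 (oxygen to ring G) are mutually meta, C4 carries the fourth oxygen, and C2 and C6 carry hydrogen. The key step exploits exactly this: C6–C1–C2–C3 map onto a 3-aryloxy-1,1-dioxygenated diene, C5 and C4 onto a β-aryloxy ynone, and the acetyl group on C4 is a latent hydroxyl.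

## Logic of the disconnections

35 ⇒ 34. The nineteen O–CH3 bonds are cut. The free polyphenol is too oxidisable to carry through any other step, so it is unveiled last. The forward step must cleave every alkyl aryl ether while leaving the seven diaryl ethers intact.

34 ⇒ 32. The C4–O bond of ring F is traded for a C4–C(acetyl) bond. The acetyl group is what activates the ring synthesis, and it sits ortho to a hydroxyl, which is the favourable case for a peroxide rearrangement with aryl migration. The forward step needs a hindered, hydrogen-bonded ketone to migrate cleanly.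

32 ⇒ 29 + 10. The C5–C6 and C3–C4 bonds of ring F are cut. This splits the octamer into a five-ring and a two-ring fragment, and both ethers of ring F are carried in on non-aromatic carbons, so no aryl–oxygen coupling is needed at ring F. The forward step must deliver one regiochemistry and must be faster than the decomposition of two sensitive partners.

29 ⇒ 28 ⇒ 26 + 27. The O–Si bond is cut first, then the vinyl C–O bond to the ring E oxygen. The diene carbons come from a four-carbon alkynoate, and the ring E oxygen is attached by conjugate addition. The forward steps need γ-deprotonation of the enoate and immediate use of the ketene acetal.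

10 ⇒ 7 + 8 ⇒ 5 + 6. The acyl–alkyne C–C bond is cut, then the O–C(sp2) bond to the ring G oxygen. The two alkyne carbons come from a C2 chloroalkene and the acetyl group from an amide. The forward steps need an aryloxyacetylide that survives long enough to be acylated once.

26 ⇒ 24 ⇒ 23 + 2, then 23 ⇒ 21 ⇒ 20 + 14, 20 ⇒ 18 ⇒ 17 + 12 and 17 ⇒ 15 ⇒ 13 + 14. Each phenol is traced to an aryl aldehyde (C–O for C–CHO), and each aldehyde is cut at the aryl–O bond made at its bromide carbon. Every ring thus enters as a bromo-formyl arene whose formyl group first activates the C–Br bond (ortho or para) and then becomes the next phenol. This reduces the pentamer to three small bromoaldehydes and one phenol. The demand is that hindered phenoxides couple, most severely in 23 + 2.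

5 ⇒ 3 ⇒ 1 + 2. The same pair of cuts gives the two-ring phenol from two simple monomers; the coupling is the least hindered of the series.

12 ⇒ 11. The C–CHO bond is cut. The only free ring position of 11 is the one required, so the formylation has no regiochemical choice.

## Other disconnections considered

Alternative 1: The cut is the C1–C6 bond of ring A. In the forward sense the open-chain triketide ester methyl 6-[4-(benzyloxy)-3,5-dimethoxyphenoxy]-3,5-dioxohexanoate A1 would be closed by base (Claisen-type attack of the aryloxy-bearing C6 carbanion on the ester) to the two-ring triol 2-[4-(benzyloxy)-3,5-dimethoxyphenoxy]benzene-1,3,5-triol A2.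
- In favour: the A–O–B ether would exist before ring A does, so no aryl–oxygen coupling is needed at the di-ortho-substituted carbon of ring A. In this respect it is the equal of the chosen key step, which does the same for ring F. It is the better of the two in reagent simplicity, since it needs only an alkoxide and no silyl ketene acetal or ynol ether.
- Against: C2 and C4 of A1 are far more acidic than C6, so the required carbanion is available only through a polyanion. Ring closure through oxygen to a pyran-2-one is the usual fate of 3,5-dioxo esters. The three hydroxyls of A2 would have to be re-protected before any coupling or strong base.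
- Comparison: it builds a terminal ring and the least demanding of the seven ethers, which step 6 forms in one operation from 13 and 14. It gains no convergence, adds several steps, and leaves ring F and the congested ethers untouched.

Alternative 2: The cut is the C–C bond of ring C between the ketene carbon and the aryloxy-bearing vinyl carbon. In the forward sense the racemic cyclobutenone 4-[(E)-2-(AB-O)ethenyl]-2,3,4-trimethoxycyclobut-2-en-1-one A3 would be heated; four-electron ring opening to a vinylketene and six-electron closure would give the three-ring phenol 6-(AB-O)-2,3,4-trimethoxyphenol A4.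
- In favour: A4 is identical with compound 20 of the chosen route, so this alternative could replace steps 5, 8 and 9. It is the better on two points: the pentaoxygenated ring C would arise with unambiguous regiochemistry in a reagent-free thermal step, and the tri-ortho B–O–C ether would be made on a vinyl carbon and not by coupling.
- Against: A3 needs an (E)-2-aryloxyvinyl metal reagent derived from 17, which can lose aryloxide by β-elimination, followed by addition to a squaric ester and O-methylation. That is about four operations from 17 against two from 17 plus step 5.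
- Comparison: it is a linear, early-stage ring synthesis that makes no contribution to ring F or to the D–O–E ether. It is compatible with the chosen plan but not shorter.

Alternative 3: The cut is two C–C bonds of ring D. In the forward sense the magnesium enolate of dimethyl (2E)-3-(ABC-O)pent-2-enedioate A5 would be C-acylated at both flanking carbons by the 2-aryloxymalonyl dichloride A6, which carries rings E to H, to give the octamer A7 with ring D as a dihydroxy diester.
- In favour: it is as convergent as the chosen plan (three plus four rings against five plus two, one ring formed in each). It is the better on one important point: the tetra-ortho D–O–E ether and the C–O–D ether would both pre-exist on sp3 or vinyl carbons, which removes the weakest conventional step of the chosen route (step 12).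
- Against: malonyl dichlorides usually react with enolisable 1,3-dicarbonyl partners by C,O-acylation to pyranones, and A6 can form a ketene. The ionic acylation has no orbital control comparable to the matched polarisation of the cycloaddition. A7 needs ester hydrolysis and a double decarboxylation on a very large substrate before deprotection, three operations after the key step against two. Fragment A6 still contains ring F with its two ethers, which would have to be made by couplings or by a ring synthesis of the chosen kind.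
- Comparison: on structure the two plans are similar in convergence. On mechanism the chosen plan should have the better-defined selectivity. On step economy the alternative is longer, because it does not dispose of ring F.

Key step: step 16

Remarks on the chemistry and on names:
- Compounds 1, 2, 11, 13 and 14 are taken as catalogue compounds; 2 and 13 are otherwise each one standard step from 3,4,5-trimethoxybenzaldehyde and 2,4,6-trimethoxybenzaldehyde.
- A ring-by-ring comparison of 29, 10 and 32 with 35 shows the same oxygenation pattern in every ring, so no structure needed correction and both precursors are kept unchanged. The C1 geometry of 29 is written as (1Z) (silylation of the chelated s-cis dienolate), but it has no consequence because C1 becomes an aromatic carbon.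
- Abbreviations in names:
  - AB-O = 2,6-dimethoxy-4-(2,4,6-trimethoxyphenoxy)phenoxy
  - ABC-O = 6-(AB-O)-2,3,4-trimethoxyphenoxy
  - ABCD-O = 4-(ABC-O)-2,6-dimethoxyphenoxy
  - ABCDE-O = 2-(ABCD-O)-3,4,5-trimethoxyphenoxy
  - GH-O = 3,4,5-trimethoxy-2-(3,4,5-trimethoxyphenoxy)phenoxy

## Route

Step 1
Reactants: 1 3,4,5-trimethoxyphenol; 2 2-bromo-3,4,5-trimethoxybenzaldehyde
Product: 3 3,4,5-trimethoxy-2-(3,4,5-trimethoxyphenoxy)benzaldehyde
Conditions: CuI (10 mol %), picolinic acid (20 mol %), K3PO4, DMSO, 90 °C, Ar
Reagents that add atoms: none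
Why: Ullmann-type C–O coupling of an unhindered phenoxide with an aryl bromide whose ortho-formyl group eases both copper insertion and addition–elimination; the bromide carbon becomes the inner oxygen-bearing carbon of ring G and the formyl carbon is its latent outer oxygen.

Step 2
Reactants: 3
Product: 5 3,4,5-trimethoxy-2-(3,4,5-trimethoxyphenoxy)phenol (GH phenol), via aryl formate 4 (not isolated)
Conditions: mCPBA (1.2 equiv), NaHCO3, CH2Cl2, 0 °C to rt; Na2S2O3 wash; then K2CO3, MeOH, rt
Reagents that add atoms: mCPBA, O=C(OO)c1cccc(Cl)c1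
Why: Baeyer–Villiger oxidation (Dakin-type) of an electron-rich benzaldehyde; the aryl group with ortho-aryloxy and para-methoxy donors should migrate in preference to hydride, and the formate is removed by methanolysis after the peracid has been destroyed.

Step 3
Reactants: 5; 6 trichloroethylene
Product: 7 1-[(E)-1,2-dichloroethenyloxy]-3,4,5-trimethoxy-2-(3,4,5-trimethoxyphenoxy)benzene
Conditions: K2CO3, DMF, 70 °C
Reagents that add atoms: none
Why: Base-mediated vinylation of a phenol with trichloroethylene (elimination to dichloroacetylene, then anti addition of the phenoxide), which is the established entry to (E)-1,2-dichlorovinyl aryl ethers.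

Step 4
Reactants: 7; 8 N-methoxy-N-methylacetamide
Product: 10 4-(GH-O)but-3-yn-2-one, via lithium aryloxyacetylide 9 (not isolated)
Conditions: n-BuLi (2.1 equiv), THF, −78 °C; then 8, −78 to 0 °C; pH 7 phosphate buffer
Reagents that add atoms: none
Why: Elimination of HCl and chlorine–lithium exchange convert the dichlorovinyl ether into the lithium ynolate-type acetylide (ynol ether synthesis), and Weinreb amide acylation stops at the ketone because the chelated tetrahedral adduct survives until the neutral quench.

Step 5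
Reactants: 11 5-bromo-1,2,3-trimethoxybenzene
Product: 12 6-bromo-2,3,4-trimethoxybenzaldehyde
Conditions: Cl2CHOMe, TiCl4, CH2Cl2, 0 °C; then ice-cold dilute HCl
Reagents that add atoms: dichloromethyl methyl ether, COC(Cl)Cl; water, O
Why: Rieche formylation; the two free positions of 11 are equivalent and activated by an ortho and a para methoxy group, so only one aldehyde can form.

Step 6
Reactants: 13 2,4,6-trimethoxyphenol; 14 4-bromo-2,6-dimethoxybenzaldehyde
Product: 15 2,6-dimethoxy-4-(2,4,6-trimethoxyphenoxy)benzaldehyde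
Conditions: CuI (10 mol %), picolinic acid (20 mol %), K3PO4, DMSO, 90 °C, Ar
Reagents that add atoms: none
Why: Ullmann-type C–O coupling in which the hindered partner is the nucleophile and the bromide is unhindered and activated by the para-formyl group; the picolinic acid system is suited to 2,6-disubstituted phenols.

Step 7
Reactants: 15
Product: 17 2,6-dimethoxy-4-(2,4,6-trimethoxyphenoxy)phenol (AB phenol), via aryl formate 16 (not isolated)
Conditions: mCPBA (1.2 equiv), NaHCO3, CH2Cl2, 0 °C to rt; Na2S2O3 wash; then K2CO3, MeOH, rt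
Reagents that add atoms: mCPBA, O=C(OO)c1cccc(Cl)c1
Why: Baeyer–Villiger oxidation (Dakin-type); a 2,6-dimethoxy-4-aryloxyphenyl group is a strongly migrating aryl group, and the oxidant is removed before the oxidisable phenol is set free.

Step 8
Reactants: 17; 12
Product: 18 6-(AB-O)-2,3,4-trimethoxybenzaldehyde
Conditions: CuI (10 mol %), picolinic acid (20 mol %), K3PO4, DMSO, 100 °C, Ar
Reagents that add atoms: none
Why: Ullmann-type C–O coupling of a 2,6-dimethoxyphenoxide with an ortho-formyl aryl bromide that has only one ortho substituent besides hydrogen; the formyl group is placed on the carbon that must become the inner oxygen of ring C.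

Step 9
Reactants: 18
Product: 20 6-(AB-O)-2,3,4-trimethoxyphenol (ABC phenol), via aryl formate 19 (not isolated)
Conditions: mCPBA (1.2 equiv), NaHCO3, CH2Cl2, 0 °C to rt; Na2S2O3 wash; then K2CO3, MeOH, rt
Reagents that add atoms: mCPBA, O=C(OO)c1cccc(Cl)c1
Why: Baeyer–Villiger oxidation (Dakin-type) of an aldehyde flanked by methoxy and aryloxy donors with a para-methoxy group, followed by methanolysis of the formate.

Step 10
Reactants: 20; 14
Product: 21 4-(ABC-O)-2,6-dimethoxybenzaldehyde
Conditions: CuI (10 mol %), picolinic acid (20 mol %), K3PO4, DMSO, 100 °C, Ar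
Reagents that add atoms: none
Why: Ullmann-type C–O coupling of a di-ortho-substituted phenoxide with the unhindered, para-formyl-activated bromide already used in step 6.

Step 11
Reactants: 21
Product: 23 4-(ABC-O)-2,6-dimethoxyphenol (ABCD phenol), via aryl formate 22 (not isolated)
Conditions: mCPBA (1.2 equiv), NaHCO3, CH2Cl2, 0 °C to rt; Na2S2O3 wash; then K2CO3, MeOH, rt
Reagents that add atoms: mCPBA, O=C(OO)c1cccc(Cl)c1
Why: Baeyer–Villiger oxidation (Dakin-type), the same substitution pattern around the formyl group as in step 7.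

Step 12
Reactants: 23; 2
Product: 24 2-(ABCD-O)-3,4,5-trimethoxybenzaldehyde
Conditions: CuI (20 mol %), picolinic acid (40 mol %), K3PO4, 2 (2 equiv), DMSO, 110 °C, Ar
Reagents that add atoms: none
Why: Ullmann-type C–O coupling forming the tetra-ortho-substituted D–O–E ether; the ortho-formyl group of 2 activates the hindered bromide, the 2,6-dimethoxyphenoxide is electron-rich and its flanking groups are small, and the cheap electrophile can be used in excess.

Step 13
Reactants: 24
Product: 26 2-(ABCD-O)-3,4,5-trimethoxyphenol (ABCDE phenol), via aryl formate 25 (not isolated)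
Conditions: mCPBA (1.2 equiv), NaHCO3, CH2Cl2, 0 °C to rt; Na2S2O3 wash; then K2CO3, MeOH, rt
Reagents that add atoms: mCPBA, O=C(OO)c1cccc(Cl)c1
Why: Baeyer–Villiger oxidation (Dakin-type), the same substitution pattern around the formyl group as in step 2.

Step 14
Reactants: 26; 27 methyl but-2-ynoate
Product: 28 methyl (2E)-3-(ABCDE-O)but-2-enoate
Conditions: Cs2CO3 (0.3 equiv), 27 (2 equiv), DMF, 70 °C
Reagents that add atoms: none
Why: Base-catalysed oxa-Michael addition of a phenoxide to an alkynoate; the E enoate is the thermodynamic isomer under the equilibrating conditions, and any Z or deconjugated isomer would give the same dienolate in step 15.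

Step 15
Reactants: 28
Product: 29 (1Z)-3-(ABCDE-O)-1-methoxy-1-(trimethylsilyloxy)buta-1,3-diene
Conditions: LiN(iPr)2 (1.2 equiv), THF, −78 °C; Me3SiCl (1.5 equiv), −78 to 0 °C; evaporate, dry toluene, filter under Ar; used crude at once
Reagents that add atoms: chlorotrimethylsilane, C[Si](C)(C)Cl
Why: Kinetic γ-deprotonation of a 3-oxy-substituted crotonate (the methyl group lies cis to the ester) and O-silylation of the dienolate, as in the preparation of 1,3-dioxygenated 1-silyloxydienes of the Brassard type.

Step 16
Reactants: 29; 10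
Product: 32 1-[4-(ABCDE-O)-6-(GH-O)-2-hydroxyphenyl]ethanone, via cycloadduct 30 (not isolated), via aryl trimethylsilyl ether 31 (not isolated)
Conditions: 10 (1.5 equiv), toluene, 25 to 80 °C, Ar; then 0.5 M HCl, THF, 0 °C
Reagents that add atoms: none
Why: Proposed new method: the silyl ketene acetal diene 29 should add to the electron-poor alkyne of 10 in a polarised, asynchronous [4+2] cycloaddition in which the nucleophilic CH2 terminus bonds first to the β-carbon of the ynone (the carbon bearing the ring G oxygen) and the ketal carbon then closes onto the acetyl-bearing α-carbon; the closest known reaction type is the Diels–Alder aromatisation of 1-alkoxy-1-silyloxybuta-1,3-dienes with alkynones and alkynoates to acylresorcinols, of which a β-aryloxy (push–pull) ynone is an untested member. Ring F is closed intermolecularly as a six-membered carbocycle in the [4+2] mode, giving the cyclohexa-1,4-diene 30. Its mixed ketal carbon should expel methanol in a 1,4-elimination driven by aromatisation to give the silyl ether 31, which dilute acid cleaves to the hydrogen-bonded phenol 32. No stereocentre remains: the ketal carbon of 30 is formed as a racemate and is flattened on aromatisation, and for the same reason the C1 geometry of 29 is irrelevant. The step needs one regiochemistry, and matched polarisation secures it: the largest HOMO coefficient of 29 is at its CH2 terminus and the largest LUMO coefficient of 10 is at the carbon β to the carbonyl, the aryloxy donor lowering the reactivity of 10 but not reversing this sense. This places the two aryloxy groups meta to each other and the acetyl group between the new hydroxyl and the ring G oxygen. Excess 10 and anhydrous, acid-free conditions protect the labile ketene acetal until it has reacted.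

Step 17
Reactants: 32
Product: 34 5-(ABCDE-O)-3-(GH-O)benzene-1,2-diol, via aryl acetate 33 (not isolated)
Conditions: H2O2 (30 % aq, 3 equiv), NaOH (3 equiv), THF/H2O, 0 °C to rt, Ar; then Na2S2O3, dilute HCl
Reagents that add atoms: hydrogen peroxide, OO
Why: Dakin oxidation of an ortho-hydroxyaryl ketone; the phenoxide drives migration of the electron-rich aryl group from carbon to oxygen and the resulting acetate is saponified in the same flask to the catechol.

Step 18
Reactants: 34
Product: 35 CNP0309601.0 (34 with all nineteen methoxy groups replaced by hydroxy groups; 21 OH)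
Conditions: BBr3 (40 equiv), CH2Cl2, −78 °C to rt, Ar; then MeOH, H2O; Sephadex LH-20 under Ar
Reagents that add atoms: none
Why: Lewis acid ether cleavage; bromide attacks the methyl group of each boron-complexed alkyl aryl ether, whereas diaryl ethers offer no sp3 carbon and should survive.

## Compound list

1 | 3,4,5-trimethoxyphenol | COc1cc(O)cc(OC)c1OC | starting material
2 | 2-bromo-3,4,5-trimethoxybenzaldehyde | O=Cc1cc(OC)c(OC)c(OC)c1Br | starting material
3 | 3,4,5-trimethoxy-2-(3,4,5-trimethoxyphenoxy)benzaldehyde | O=Cc1cc(OC)c(OC)c(OC)c1Oc1cc(OC)c(OC)c(OC)c1 | intermediate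
4 | 3,4,5-trimethoxy-2-(3,4,5-trimethoxyphenoxy)phenyl formate | O=COc1cc(OC)c(OC)c(OC)c1Oc1cc(OC)c(OC)c(OC)c1 | intermediate
5 | 3,4,5-trimethoxy-2-(3,4,5-trimethoxyphenoxy)phenol (GH phenol) | Oc1cc(OC)c(OC)c(OC)c1Oc1cc(OC)c(OC)c(OC)c1 | intermediate
6 | trichloroethylene | ClC=C(Cl)Cl | starting material
7 | 1-[(E)-1,2-dichloroethenyloxy]-3,4,5-trimethoxy-2-(3,4,5-trimethoxyphenoxy)benzene | Cl/C=C(Cl)\Oc1cc(OC)c(OC)c(OC)c1Oc1cc(OC)c(OC)c(OC)c1 | intermediate
8 | N-methoxy-N-methylacetamide | CC(=O)N(C)OC | starting material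
9 | lithium 2-(GH-O)ethynide | [Li]C#COc1cc(OC)c(OC)c(OC)c1Oc1cc(OC)c(OC)c(OC)c1 | intermediate
10 | 4-(GH-O)but-3-yn-2-one | CC(=O)C#COc1cc(OC)c(OC)c(OC)c1Oc1cc(OC)c(OC)c(OC)c1 | intermediate
11 | 5-bromo-1,2,3-trimethoxybenzene | COc1cc(Br)cc(OC)c1OC | starting material
12 | 6-bromo-2,3,4-trimethoxybenzaldehyde | O=Cc1c(Br)cc(OC)c(OC)c1OC | intermediate
13 | 2,4,6-trimethoxyphenol | COc1cc(OC)c(O)c(OC)c1 | starting material
14 | 4-bromo-2,6-dimethoxybenzaldehyde | COc1cc(Br)cc(OC)c1C=O | starting material
15 | 2,6-dimethoxy-4-(2,4,6-trimethoxyphenoxy)benzaldehyde | COc1cc(OC)c(Oc2cc(OC)c(C=O)c(OC)c2)c(OC)c1 | intermediate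
16 | 2,6-dimethoxy-4-(2,4,6-trimethoxyphenoxy)phenyl formate | COc1cc(OC)c(Oc2cc(OC)c(OC=O)c(OC)c2)c(OC)c1 | intermediate
17 | 2,6-dimethoxy-4-(2,4,6-trimethoxyphenoxy)phenol (AB phenol) | COc1cc(OC)c(Oc2cc(OC)c(O)c(OC)c2)c(OC)c1 | intermediate
18 | 6-(AB-O)-2,3,4-trimethoxybenzaldehyde | COc1cc(OC)c(Oc2cc(OC)c(Oc3cc(OC)c(OC)c(OC)c3C=O)c(OC)c2)c(OC)c1 | intermediate
19 | 6-(AB-O)-2,3,4-trimethoxyphenyl formate | COc1cc(OC)c(Oc2cc(OC)c(Oc3cc(OC)c(OC)c(OC)c3OC=O)c(OC)c2)c(OC)c1 | intermediate
20 | 6-(AB-O)-2,3,4-trimethoxyphenol (ABC phenol) | COc1cc(OC)c(Oc2cc(OC)c(Oc3cc(OC)c(OC)c(OC)c3O)c(OC)c2)c(OC)c1 | intermediate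
21 | 4-(ABC-O)-2,6-dimethoxybenzaldehyde | COc1cc(OC)c(Oc2cc(OC)c(Oc3cc(OC)c(OC)c(OC)c3Oc3cc(OC)c(C=O)c(OC)c3)c(OC)c2)c(OC)c1 | intermediate
22 | 4-(ABC-O)-2,6-dimethoxyphenyl formate | COc1cc(OC)c(Oc2cc(OC)c(Oc3cc(OC)c(OC)c(OC)c3Oc3cc(OC)c(OC=O)c(OC)c3)c(OC)c2)c(OC)c1 | intermediate
23 | 4-(ABC-O)-2,6-dimethoxyphenol (ABCD phenol) | COc1cc(OC)c(Oc2cc(OC)c(Oc3cc(OC)c(OC)c(OC)c3Oc3cc(OC)c(O)c(OC)c3)c(OC)c2)c(OC)c1 | intermediate
24 | 2-(ABCD-O)-3,4,5-trimethoxybenzaldehyde | COc1cc(OC)c(Oc2cc(OC)c(Oc3cc(OC)c(OC)c(OC)c3Oc3cc(OC)c(Oc4c(C=O)cc(OC)c(OC)c4OC)c(OC)c3)c(OC)c2)c(OC)c1 | intermediate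
25 | 2-(ABCD-O)-3,4,5-trimethoxyphenyl formate | COc1cc(OC)c(Oc2cc(OC)c(Oc3cc(OC)c(OC)c(OC)c3Oc3cc(OC)c(Oc4c(OC=O)cc(OC)c(OC)c4OC)c(OC)c3)c(OC)c2)c(OC)c1 | intermediate
26 | 2-(ABCD-O)-3,4,5-trimethoxyphenol (ABCDE phenol) | COc1cc(OC)c(Oc2cc(OC)c(Oc3cc(OC)c(OC)c(OC)c3Oc3cc(OC)c(Oc4c(O)cc(OC)c(OC)c4OC)c(OC)c3)c(OC)c2)c(OC)c1 | intermediate
27 | methyl but-2-ynoate | CC#CC(=O)OC | starting material
28 | methyl (2E)-3-(ABCDE-O)but-2-enoate | COc1cc(OC)c(Oc2cc(OC)c(Oc3cc(OC)c(OC)c(OC)c3Oc3cc(OC)c(Oc4c(O/C(C)=C/C(=O)OC)cc(OC)c(OC)c4OC)c(OC)c3)c(OC)c2)c(OC)c1 | intermediate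
29 | (1Z)-3-(ABCDE-O)-1-methoxy-1-(trimethylsilyloxy)buta-1,3-diene | COc1cc(OC)c(Oc2cc(OC)c(Oc3cc(OC)c(OC)c(OC)c3Oc3cc(OC)c(Oc4c(OC(=C)/C=C(/OC)O[Si](C)(C)C)cc(OC)c(OC)c4OC)c(OC)c3)c(OC)c2)c(OC)c1 | intermediate
30 | racemic 1-[4-(ABCDE-O)-2-(GH-O)-6-methoxy-6-(trimethylsilyloxy)cyclohexa-1,4-dien-1-yl]ethanone | COc1cc(OC)c(Oc2cc(OC)c(Oc3cc(OC)c(OC)c(OC)c3Oc3cc(OC)c(Oc4c(OC5=CC(OC)(O[Si](C)(C)C)C(C(C)=O)=C(Oc6cc(OC)c(OC)c(OC)c6Oc6cc(OC)c(OC)c(OC)c6)C5)cc(OC)c(OC)c4OC)c(OC)c3)c(OC)c2)c(OC)c1 | intermediate
31 | 1-[4-(ABCDE-O)-6-(GH-O)-2-(trimethylsilyloxy)phenyl]ethanone | COc1cc(OC)c(Oc2cc(OC)c(Oc3cc(OC)c(OC)c(OC)c3Oc3cc(OC)c(Oc4c(Oc5cc(O[Si](C)(C)C)c(C(C)=O)c(Oc6cc(OC)c(OC)c(OC)c6Oc6cc(OC)c(OC)c(OC)c6)c5)cc(OC)c(OC)c4OC)c(OC)c3)c(OC)c2)c(OC)c1 | intermediate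
32 | 1-[4-(ABCDE-O)-6-(GH-O)-2-hydroxyphenyl]ethanone | COc1cc(OC)c(Oc2cc(OC)c(Oc3cc(OC)c(OC)c(OC)c3Oc3cc(OC)c(Oc4c(Oc5cc(O)c(C(C)=O)c(Oc6cc(OC)c(OC)c(OC)c6Oc6cc(OC)c(OC)c(OC)c6)c5)cc(OC)c(OC)c4OC)c(OC)c3)c(OC)c2)c(OC)c1 | intermediate
33 | 4-(ABCDE-O)-2-(GH-O)-6-hydroxyphenyl acetate | COc1cc(OC)c(Oc2cc(OC)c(Oc3cc(OC)c(OC)c(OC)c3Oc3cc(OC)c(Oc4c(Oc5cc(O)c(OC(C)=O)c(Oc6cc(OC)c(OC)c(OC)c6Oc6cc(OC)c(OC)c(OC)c6)c5)cc(OC)c(OC)c4OC)c(OC)c3)c(OC)c2)c(OC)c1 | intermediate
34 | 5-(ABCDE-O)-3-(GH-O)benzene-1,2-diol | COc1cc(OC)c(Oc2cc(OC)c(Oc3cc(OC)c(OC)c(OC)c3Oc3cc(OC)c(Oc4c(Oc5cc(O)c(O)c(Oc6cc(OC)c(OC)c(OC)c6Oc6cc(OC)c(OC)c(OC)c6)c5)cc(OC)c(OC)c4OC)c(OC)c3)c(OC)c2)c(OC)c1 | intermediate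
35 | CNP0309601.0 (34 with all nineteen methoxy groups as hydroxy groups) | Oc1cc(O)c(Oc2cc(O)c(Oc3cc(O)c(O)c(O)c3Oc3cc(O)c(Oc4c(Oc5cc(O)c(O)c(Oc6cc(O)c(O)c(O)c6Oc6cc(O)c(O)c(O)c6)c5)cc(O)c(O)c4O)c(O)c3)c(O)c2)c(O)c1 | target

## Step count and least certain steps

Total: 18 steps. Longest linear sequence: 13 steps (steps 6 to 18, from 13 and 14).

Step 16 (the step that carries the label for a new method). The most likely failure is that cycloaddition is too slow: the aryloxy donor deactivates the ynone and both partners are bulky, so hydrolysis or silyl migration of the ketene acetal and hydration or oligomerisation of the ynone can outrun ring formation. A stepwise Michael pathway could also end in loss of aryloxide from the β-carbon instead of ring closure. The fallback uses known nucleophilic aromatic substitution and sets out from 26 and 5.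
- Phenol 26 with excess 2',4',6'-trifluoroacetophenone (K2CO3, DMSO, 25 to 40 °C) should displace the fluoride para to the acetyl group, the position favoured in polar aprotic solvents, to give 1-[4-(ABCDE-O)-2,6-difluorophenyl]ethanone F1.
- Phenol 5 (K2CO3, DMSO, 80 °C) should then displace one of the two equivalent ortho fluorides to give 1-[4-(ABCDE-O)-2-fluoro-6-(GH-O)phenyl]ethanone F2.
- KOH in DMSO/H2O at 80 °C should exchange the last activated fluoride for hydroxyl, and the sequence comes back to the route at 32.

Step 12. The most likely failure is stalled C–O bond formation between a phenoxide flanked by two methoxy groups and a bromide flanked by formyl and methoxy, with protodebromination of 2 and oxidative loss of the valuable phenoxide taking over. The fallback changes the order of assembly and sets out from 20.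
- Commercial 4-bromo-2,6-dimethoxyphenol and 2 are joined first, where large excess and forcing conditions are affordable (Cs2CO3, NMP, 130 °C, with or without CuI), to give 2-(4-bromo-2,6-dimethoxyphenoxy)-3,4,5-trimethoxybenzaldehyde F3.
- F3 is then coupled with 20 (CuI, picolinic acid, K3PO4, DMSO, 110 °C), a union of the less encumbered type of step 10. This comes back to the route at 24 and replaces steps 10 to 12.

Step 4. The most likely failures are competing ortho-lithiation of the polymethoxyarene, proton transfer from the amide to the acetylide, and hydration of the push–pull ynone during work-up. The fallback sets out from 7.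
- Acetylide 9 is generated as before and trapped with acetaldehyde at −78 °C to give racemic 4-(GH-O)but-3-yn-2-ol F4.
- F4 is oxidised under neutral conditions (MnO2, CH2Cl2, rt), which avoids both the tetrahedral intermediate and any acidic quench, and the sequence comes back to the route at 10.

Step 17. The most likely failure is slow aryl migration at a ketone flanked by a hydrogen-bonded hydroxyl and an aryloxy group, so that alkaline peroxide oxidises the emerging catechol instead. The fallback sets out from 32.
- Acetylation (Ac2O, pyridine) gives 2-acetyl-5-(ABCDE-O)-3-(GH-O)phenyl acetate F5.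
- Baeyer–Villiger oxidation under non-basic conditions (mCPBA, Na2HPO4, CH2Cl2, with CF3CO2H as catalyst if needed) gives 5-(ABCDE-O)-3-(GH-O)-1,2-phenylene diacetate F6.
- Methanolysis (K2CO3, degassed MeOH) comes back to the route at 34.

Step 18. The most likely failures are incomplete cleavage of nineteen ethers, giving mixtures of partial methyl ethers, and oxidative loss of the free polyphenol during isolation. The fallback sets out from 34.
- The ethers are cleaved by a hard acid and soft nucleophile pair (AlCl3, EtSH, CH2Cl2, 0 °C to rt).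
- The crude polyphenol is acetylated in the same flask (Ac2O, pyridine) to the air-stable 21-fold acetate of 35 F7, which can be purified on silica.
- Acid-catalysed methanolysis (AcCl cat., degassed MeOH) comes back to the route at 35.

## Further compounds

F1 | step 16 | 1-[4-(ABCDE-O)-2,6-difluorophenyl]ethanone | COc1cc(OC)c(Oc2cc(OC)c(Oc3cc(OC)c(OC)c(OC)c3Oc3cc(OC)c(Oc4c(Oc5cc(F)c(C(C)=O)c(F)c5)cc(OC)c(OC)c4OC)c(OC)c3)c(OC)c2)c(OC)c1
F2 | step 16 | 1-[4-(ABCDE-O)-2-fluoro-6-(GH-O)phenyl]ethanone | COc1cc(OC)c(Oc2cc(OC)c(Oc3cc(OC)c(OC)c(OC)c3Oc3cc(OC)c(Oc4c(Oc5cc(F)c(C(C)=O)c(Oc6cc(OC)c(OC)c(OC)c6Oc6cc(OC)c(OC)c(OC)c6)c5)cc(OC)c(OC)c4OC)c(OC)c3)c(OC)c2)c(OC)c1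
F3 | step 12 | 2-(4-bromo-2,6-dimethoxyphenoxy)-3,4,5-trimethoxybenzaldehyde | O=Cc1cc(OC)c(OC)c(OC)c1Oc1c(OC)cc(Br)cc1OC
F4 | step 4 | racemic 4-(GH-O)but-3-yn-2-ol | CC(O)C#COc1cc(OC)c(OC)c(OC)c1Oc1cc(OC)c(OC)c(OC)c1
F5 | step 17 | 2-acetyl-5-(ABCDE-O)-3-(GH-O)phenyl acetate | COc1cc(OC)c(Oc2cc(OC)c(Oc3cc(OC)c(OC)c(OC)c3Oc3cc(OC)c(Oc4c(Oc5cc(OC(C)=O)c(C(C)=O)c(Oc6cc(OC)c(OC)c(OC)c6Oc6cc(OC)c(OC)c(OC)c6)c5)cc(OC)c(OC)c4OC)c(OC)c3)c(OC)c2)c(OC)c1
F6 | step 17 | 5-(ABCDE-O)-3-(GH-O)-1,2-phenylene diacetate | COc1cc(OC)c(Oc2cc(OC)c(Oc3cc(OC)c(OC)c(OC)c3Oc3cc(OC)c(Oc4c(Oc5cc(OC(C)=O)c(OC(C)=O)c(Oc6cc(OC)c(OC)c(OC)c6Oc6cc(OC)c(OC)c(OC)c6)c5)cc(OC)c(OC)c4OC)c(OC)c3)c(OC)c2)c(OC)c1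
F7 | step 18 | 21-fold acetate of 35 | CC(=O)Oc1cc(OC(C)=O)c(Oc2cc(OC(C)=O)c(Oc3cc(OC(C)=O)c(OC(C)=O)c(OC(C)=O)c3Oc3cc(OC(C)=O)c(Oc4c(Oc5cc(OC(C)=O)c(OC(C)=O)c(Oc6cc(OC(C)=O)c(OC(C)=O)c(OC(C)=O)c6Oc6cc(OC(C)=O)c(OC(C)=O)c(OC(C)=O)c6)c5)cc(OC(C)=O)c(OC(C)=O)c4OC(C)=O)c(OC(C)=O)c3)c(OC(C)=O)c2)c(OC(C)=O)c1
A1 | alternative 1 | methyl 6-[4-(benzyloxy)-3,5-dimethoxyphenoxy]-3,5-dioxohexanoate | COC(=O)CC(=O)CC(=O)COc1cc(OC)c(OCc2ccccc2)c(OC)c1
A2 | alternative 1 | 2-[4-(benzyloxy)-3,5-dimethoxyphenoxy]benzene-1,3,5-triol | Oc1cc(O)c(Oc2cc(OC)c(OCc3ccccc3)c(OC)c2)c(O)c1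
A3 | alternative 2 | racemic 4-[(E)-2-(AB-O)ethenyl]-2,3,4-trimethoxycyclobut-2-en-1-one | COC1=C(OC)C(OC)(/C=C/Oc2c(OC)cc(Oc3c(OC)cc(OC)cc3OC)cc2OC)C1=O
A4 | alternative 2 | 6-(AB-O)-2,3,4-trimethoxyphenol (identical with 20) | COc1cc(OC)c(Oc2cc(OC)c(Oc3cc(OC)c(OC)c(OC)c3O)c(OC)c2)c(OC)c1
A5 | alternative 3 | dimethyl (2E)-3-(ABC-O)pent-2-enedioate | COc1cc(OC)c(Oc2cc(OC)c(Oc3cc(OC)c(OC)c(OC)c3O/C(CC(=O)OC)=C/C(=O)OC)c(OC)c2)c(OC)c1
A6 | alternative 3 | 2-{2-[3,4-dimethoxy-5-(GH-O)phenoxy]-4,5,6-trimethoxyphenoxy}propanedioyl dichloride | O=C(Cl)C(C(Cl)=O)Oc1c(Oc2cc(OC)c(OC)c(Oc3cc(OC)c(OC)c(OC)c3Oc3cc(OC)c(OC)c(OC)c3)c2)cc(OC)c(OC)c1OC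
A7 | alternative 3 | octamer with ring D as dimethyl 2,4-dihydroxybenzene-1,3-dicarboxylate, other rings as methyl ethers | COc1cc(OC)c(Oc2cc(OC)c(Oc3cc(OC)c(OC)c(OC)c3Oc3c(C(=O)OC)c(O)c(Oc4c(Oc5cc(OC)c(OC)c(Oc6cc(OC)c(OC)c(OC)c6Oc6cc(OC)c(OC)c(OC)c6)c5)cc(OC)c(OC)c4OC)c(O)c3C(=O)OC)c(OC)c2)c(OC)c1
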